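Compound numbers are those of the step list and the compound list below. Ring A is the 4-methoxyphenyl ring, ring B the benzo ring of the chromene (C4a, C5, C6, C7, C8, C8a) and ring C the pyran (O1, C2, C3, C4).

Remark on the chemistry: 6, 7 and the transient adduct 14 are racemic and their stereocenters vanish before the achiral target, so no stereocontrol is planned. Silyl ether 15 is assumed to survive a non-aqueous work-up, and any 16 formed early is simply carried into step 9.

## Analysis of the target

Dielsianone 20 is an achiral benzil: a 1,2-diketone links ring A to C6 of a 2,2-dimethyl-2H-chromene made of ring B and ring C. There is no stereocenter, so the problem is one of regiochemistry and functional-group tolerance. Ring B is pentasubstituted: C4 on C4a, a free hydroxyl on C5, the acyl group on C6, methoxy on C8 and O1 on C8a, with C7–H the only open position. Its three oxygens must end up different: O5 free and hydrogen-bonded to the C6 carbonyl, O8 methylated, O1 inside ring C. The sensitive groups are the C3=C4 double bond with its tertiary allylic aryl ether (acid, electrophiles), the 1,2-diketone (nucleophiles and base) and the electron-rich arenes. Stepwise aromatic substitution would have to choose between C6 and C7 and between three similar oxygens, and that is the real difficulty. The route rests on reading ring B as two pieces: C8(OMe)–C8a(O)–C4a(C)–C5(O) is an oxygenated diene, and C7(H)–C6(acyl) is what a terminal alkynyl ketone supplies. A benzannulation of the two is possible if a two-carbon bridge absent from the target can be shed afterwards.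

## Retrosynthetic reasoning

**O5–CH3 bond; 20 back to 18.** The C5 hydroxyl is masked as a methyl ether until the end. A free O5 earlier would compete with O1 for the prenyl group, since both flank C4a. The methyl ortho to the C6 carbonyl is the one methyl ether that a chelating boron trihalide removes selectively, so a common protecting group is still distinguishable at the last step.

**Benzylic C=O; 18 back to 17.** The outer carbonyl of the diketone is taken back to a methylene. A deoxybenzoin survives the heat of the ring-forming step, whereas a benzil or an ynedione would not. The methylene is doubly activated (aryl and carbonyl), so a selenium-based oxidant should convert it. This must follow ring C closure, because the same oxidant would attack the allylic methyl groups of a free prenyl chain.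

**O1–C2 bond; 17 back to 16, and 16 back to 15.** Ring C is opened to an ortho-prenyl phenol. The forward reaction is an oxidative 6-endo closure of the C8a oxygen onto the trisubstituted alkene, which creates the C3=C4 bond in the same step. In 15 only the C8a oxygen is a silyl ether, so only it is freed and the direction of closure is fixed.

**C8–C7 and C5–C6 bonds; 15 back to 9 and 13 through 14.** Ring B is cut into diene 9 and ynone 13. In the forward direction they form the bicyclic adduct 14, which aromatises by losing its saturated two-carbon bridge as a gas. This one operation places every ring B substituent: the acyl at C6 beside O5, hydrogen at C7, and three oxygens that are already differentiated (two methyl ethers, one silyl ether). No other cut of ring B does as much in one step. The forward reaction has to deliver the right regiochemistry, which the donor pattern of 9 is set up to provide.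

**C(=O)–C(sp) bond; 13 back to 12, and 12 back to 10 and 11.** The ynone is cut at the acyl–alkyne bond. Acylation of the bis-silylated alkyne 11 by the acid chloride 10 under Lewis acid activation is direct, and the remaining silyl group of 12 is removed under buffered conditions that a terminal ynone tolerates.

**O–Si, O–CH3 and the alpha-prime C–O bond; 9 back to 7 through 8, 7 back to 6, 6 back to 4 through 5.** Diene 9 is the silyl enol ether of ketone 7. The ring carbon beside the carbonyl that carries the methoxy group is the only alpha position with a hydrogen. That methoxy group is traced back to the hydroxyl of 6, introduced by oxygen transfer to the kinetic alpha-prime enolate 5 of the vinylogous ester 4.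

**O–CH3 and C2–CH2 bonds; 4 back to 3, and 3 back to 1 and 2.** The vinylogous ester comes from O-methylation of the 2-prenyl dione 3, and the prenyl group from C-alkylation of the symmetrical dione 1 with 2. The symmetry of 1 removes any regiochemical question at this stage.

## Alternatives that were turned down

**Alternative 1:** Ring C is disconnected at C4–C3 and O1–C2 of a simple chromene, and the diketone is added afterwards. In the forward key step the salicylaldehyde 2-hydroxy-3,6-dimethoxybenzaldehyde A2, the alkenylboronic acid (2-methylprop-1-en-1-yl)boronic acid A3 and a secondary amine condense. The alkenyl group moves from boron to the iminium carbon, the amine leaves to give an ortho-quinone methide, and oxa-6π closure gives 5,8-dimethoxy-2,2-dimethyl-2H-chromene A1.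
- For: one mild, metal-free step, and A2 and A3 are simple, stable pieces. It reaches the bicyclic core faster than the chosen route.
- Against: A1 has both C6–H and C7–H free and both O5 and O8 methylated, so the hard part of 20 is still open. A Friedel–Crafts acylation on A1 must choose C6 (ortho to O5, para to O1) over C7 (ortho to O8) on a modest electronic bias, and it exposes the acid-labile C3=C4 bond to a strong Lewis acid.
- Comparison: the chosen route is longer to the core, but the cycloaddition itself places the acyl group at C6 and marks O1 by a silyl group.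

**Alternative 2:** Ring B is cut into a carbene carbon (C8), an alkenyl pair (C8a, C4a), a carbonyl ligand (C5) and an alkyne (C7, C6). In the forward key step the dihydropyranyl(methoxy)carbene complex of Cr(CO)5 A5 is heated with 1-(buta-1,3-diyn-1-yl)-4-methoxybenzene A6. Alkyne insertion, carbonyl insertion and electrocyclisation give 4-(tert-butyldimethylsilyloxy)-8-methoxy-6-[(4-methoxyphenyl)ethynyl]-2,2-dimethylchroman-5-ol A4 as a racemate.
- For: O5 arrives free and O8 methylated, so no demethylation is needed. On this point it is stronger than the chosen route. Terminal alkynes insert with dependable regiochemistry.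
- Against: the zerovalent chromium is stoichiometric. A5 needs a multistep preparation by way of an organolithium intermediate. A6 is an unstable terminal diyne with two reactive triple bonds. A4 is an air-sensitive hydroquinone monoether that must then survive oxidation of the diarylalkyne to the diketone and elimination at C4.
- Comparison: the step count is no lower. The chosen route has a late oxidation and a demethylation, but each is a well-understood single operation and the ring-forming step needs no metal.

**Alternative 3:** The diketone is cut at C6–C(=N) and C(=N)–C(=O), with the inner carbonyl carbon coming from an isocyanide. In the forward key step 8-methoxy-5-(methoxymethoxy)-2,2-dimethyl-2H-chromene A8 is lithiated at C6 and added to 2-isocyano-2,4,4-trimethylpentane A9, and the lithium aldimine is acylated in the same flask by 4-methoxybenzoyl chloride A10. The product is 2-[8-methoxy-5-(methoxymethoxy)-2,2-dimethyl-2H-chromen-6-yl]-1-(4-methoxyphenyl)-2-[(2,4,4-trimethylpentan-2-yl)imino]ethan-1-one A7, which aqueous acid would convert into 20 by hydrolysis of the imine and loss of the acetal group on O5.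
- For: it is the most convergent plan, A9 and A10 are simple reagents, and the diketone is set at the right oxidation level with no late oxidation. On this point it is stronger than the chosen route.
- Against: A8 must already carry differentiated O5 and O8 and a ring C fused between two oxygens, so the regiochemical problem of ring B is moved into the preparation of A8. Metalation must choose C6 over C7. The electrophilic A7 can take a second equivalent of nucleophile. Hydrolysis of the hindered imine needs acid that threatens the chromene.
- Comparison: the chosen route has more steps after ring formation, but it builds the substitution pattern of ring B from an inexpensive symmetrical dione instead of presupposing it.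

Key step: step 8

## Route

Step 1
Reactants: 1 cyclohexane-1,3-dione; 2 1-bromo-3-methylbut-2-ene (prenyl bromide)
Product: 3 2-(3-methylbut-2-en-1-yl)cyclohexane-1,3-dione
Conditions: KOH (1 equiv), H2O, rt to 50 °C; then dilute HCl
Reagents that add atoms: none
Why: C-alkylation of the dione enolate in water, where hydrogen bonding shields the oxygens and the soft primary allylic bromide is attacked by C2 in an SN2 reaction at its unsubstituted terminus, so the linear prenyl isomer should form.

Step 2
Reactants: 3 2-(3-methylbut-2-en-1-yl)cyclohexane-1,3-dione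
Product: 4 3-methoxy-2-(3-methylbut-2-en-1-yl)cyclohex-2-en-1-one
Conditions: Me2SO4, K2CO3, acetone, reflux
Reagents that add atoms: dimethyl sulfate, COS(=O)(=O)OC
Why: O-methylation of a 2-substituted 1,3-dione enolate by a hard methylating agent (vinylogous ester formation); the dione is symmetrical so one enol ether is possible, and the basic medium avoids acid-induced addition of the enol oxygen to the prenyl double bond.

Step 3
Reactants: 4 3-methoxy-2-(3-methylbut-2-en-1-yl)cyclohex-2-en-1-one
Product: 6 6-hydroxy-3-methoxy-2-(3-methylbut-2-en-1-yl)cyclohex-2-en-1-one (racemic), via lithium dienolate 5 (not isolated)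
Conditions: LiN(iPr)2, THF, −78 °C; then 3-phenyl-2-(phenylsulfonyl)oxaziridine, −78 °C; aq. NH4Cl
Reagents that add atoms: 3-phenyl-2-(phenylsulfonyl)oxaziridine, O=S(=O)(c1ccccc1)N1OC1c1ccccc1
Why: Kinetic deprotonation of a 3-alkoxy enone takes the alpha-prime hydrogen at C6 and gives the cross-conjugated enolate 5, to which the N-sulfonyloxaziridine transfers electrophilic oxygen (Davis enolate hydroxylation) without touching the prenyl alkene; the new stereocenter is racemic and is erased in step 5.

Step 4
Reactants: 6 6-hydroxy-3-methoxy-2-(3-methylbut-2-en-1-yl)cyclohex-2-en-1-one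
Product: 7 3,6-dimethoxy-2-(3-methylbut-2-en-1-yl)cyclohex-2-en-1-one (racemic)
Conditions: MeI, Ag2O, 4 Å molecular sieves, MeCN, rt to 40 °C, dark
Reagents that add atoms: iodomethane, CI
Why: Purdie methylation, a silver-assisted SN2 methylation of the secondary alcohol under neutral conditions, so no alkoxide forms beside the ketone (no ketol shift or C-methylation) and the vinylogous ester is left alone.

Step 5
Reactants: 7 3,6-dimethoxy-2-(3-methylbut-2-en-1-yl)cyclohex-2-en-1-one
Product: 9 1,4-dimethoxy-3-(3-methylbut-2-en-1-yl)-2-(trimethylsilyloxy)cyclohexa-1,3-diene, via lithium enolate 8 (not isolated)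
Conditions: LiN(iPr)2, THF, −78 °C; then Me3SiCl, Et3N, −78 to 0 °C; pentane, filtration, no aqueous work-up
Reagents that add atoms: chlorotrimethylsilane, C[Si](C)(C)Cl
Why: C6–H is the only hydrogen alpha to the carbonyl and kinetic lithium amide deprotonation of a 3-alkoxy enone takes it in preference to the vinylogous C4–H, helped by the inductive effect of the methoxy group; the hard silyl chloride traps enolate 8 on oxygen (silyl enol ether formation). The stereocenter of 7 is removed and the moisture-sensitive diene is used crude.

Step 6
Reactants: 10 4-methoxyphenylacetyl chloride; 11 bis(trimethylsilyl)acetylene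
Product: 12 1-(4-methoxyphenyl)-4-(trimethylsilyl)but-3-yn-2-one
Conditions: AlCl3, CH2Cl2, −20 to 0 °C (acid chloride–AlCl3 complex added to excess 11); cold dilute HCl
Reagents that add atoms: none
Why: Friedel–Crafts-type ipso-acylation of an alkynylsilane: the activated acyl chloride attacks 11 to give a beta-silyl-stabilised vinyl cation that loses its silyl group, and the deactivated product ynone keeps the second silyl group.

Step 7
Reactants: 12 1-(4-methoxyphenyl)-4-(trimethylsilyl)but-3-yn-2-one
Product: 13 1-(4-methoxyphenyl)but-3-yn-2-one
Conditions: Na2B4O7·10H2O (0.01 M aq., cat.), MeOH, rt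
Reagents that add atoms: none
Why: Protodesilylation of a carbonyl-activated alkynylsilane in borate-buffered aqueous methanol (pH near 9), mild enough to avoid the conjugate addition of methanol that stronger bases cause on a terminal ynone.

Step 8
Reactants: 9 1,4-dimethoxy-3-(3-methylbut-2-en-1-yl)-2-(trimethylsilyloxy)cyclohexa-1,3-diene; 13 1-(4-methoxyphenyl)but-3-yn-2-one
Product: 15 1-[2,5-dimethoxy-3-(3-methylbut-2-en-1-yl)-4-(trimethylsilyloxy)phenyl]-2-(4-methoxyphenyl)ethan-1-one, via bicyclo[2.2.2]octadiene adduct 14 (not isolated)
Conditions: 9 (1.5 equiv), o-xylene, 2,6-di-tert-butyl-4-methylphenol (cat.), sealed tube, 70 °C then 150 °C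
Reagents that add atoms: none
Why: A normal-demand, concerted but asynchronous [4+2] cycloaddition joins the electron-rich diene 9 to the electron-poor triple bond of 13. The C8a silyloxy group and the C5 methoxy group both push electron density onto the C8 terminus, so C8 should bond first to the ynone beta carbon (future C7) and the acyl-bearing carbon (future C6) then bonds to C5; the C8 methoxy and the C4a alkyl group push the other way, but more weakly. Ring B is closed in this suprafacial [4+2] mode as bicyclo[2.2.2]octa-2,5-diene 14, whose bridgeheads C5 and C8 are quaternary, so it cannot tautomerise. At about 150 °C 14 should undergo a retro-[4+2] cycloreversion that expels the saturated two-carbon bridge as ethylene, made irreversible by aromatisation and loss of gas. The closest known reaction type is the Alder–Rickert reaction of 2-silyloxy- and 1-methoxycyclohexa-1,3-dienes with propiolates and ynones. No stereocenter remains, because the two bridgehead centers of racemic 14 become sp2. The step needs regioselectivity, secured by the donor pattern above, and chemoselectivity: the isolated, electron-rich prenyl alkene is not a dienophile, and anhydrous base-free conditions keep the silyl enol ether intact until ethylene is lost, so the C8a oxygen emerges as the only silyl ether.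

Step 9
Reactants: 15 1-[2,5-dimethoxy-3-(3-methylbut-2-en-1-yl)-4-(trimethylsilyloxy)phenyl]-2-(4-methoxyphenyl)ethan-1-one
Product: 16 1-[4-hydroxy-2,5-dimethoxy-3-(3-methylbut-2-en-1-yl)phenyl]-2-(4-methoxyphenyl)ethan-1-one
Conditions: K2CO3 (cat.), MeOH, 0 °C; then AcOH
Reagents that add atoms: none
Why: Methanolysis of an aryl trimethylsilyl ether, the only silicon–oxygen bond in the molecule; the two methyl ethers are untouched, so only the C8a oxygen is freed.

Step 10
Reactants: 16 1-[4-hydroxy-2,5-dimethoxy-3-(3-methylbut-2-en-1-yl)phenyl]-2-(4-methoxyphenyl)ethan-1-one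
Product: 17 1-(5,8-dimethoxy-2,2-dimethyl-2H-chromen-6-yl)-2-(4-methoxyphenyl)ethan-1-one
Conditions: PdCl2(MeCN)2 (10 mol %), 1,4-benzoquinone (1.5 equiv), THF, 40 °C
Reagents that add atoms: none
Why: Wacker-type oxidative cyclisation: the phenol oxygen adds to the alkene activated by divalent palladium at its tertiary carbon (Markovnikov, 6-endo-trig), beta-hydride elimination of the benzylic C4–H gives the C3=C4 bond, and benzoquinone reoxidises zerovalent palladium. O5 is methylated, so closure can occur only through the C8a oxygen.

Step 11
Reactants: 17 1-(5,8-dimethoxy-2,2-dimethyl-2H-chromen-6-yl)-2-(4-methoxyphenyl)ethan-1-one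
Product: 18 1-(5,8-dimethoxy-2,2-dimethyl-2H-chromen-6-yl)-2-(4-methoxyphenyl)ethane-1,2-dione
Conditions: SeO2 (1.5 equiv), 1,4-dioxane/H2O, 100 °C
Reagents that add atoms: selenium dioxide, O=[Se]=O
Why: Riley oxidation of a methylene activated by both a carbonyl and an electron-rich aryl group, the classical deoxybenzoin-to-benzil conversion; ring C has no allylic C–H (C2 is quaternary), so the chromene offers the oxidant no ene pathway.

Step 12
Reactants: 18 1-(5,8-dimethoxy-2,2-dimethyl-2H-chromen-6-yl)-2-(4-methoxyphenyl)ethane-1,2-dione
Product: 20 dielsianone [1-(5-hydroxy-8-methoxy-2,2-dimethyl-2H-chromen-6-yl)-2-(4-methoxyphenyl)ethane-1,2-dione], via aryloxydichloroborane chelate 19 (not isolated)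
Conditions: BCl3 (1.2 equiv), CH2Cl2, −78 to −20 °C; then H2O, 0 °C
Reagents that add atoms: none
Why: Chelation-controlled ether cleavage: BCl3 bridges the C6 carbonyl oxygen and O5 in a six-membered chelate and chloride removes that methyl group, whereas the C8 and ring A methyl ethers have no neighbouring carbonyl; the low temperature is chosen to spare the chromene.

## Compound list

1 | cyclohexane-1,3-dione | O=C1CCCC(=O)C1 | starting material
2 | 1-bromo-3-methylbut-2-ene (prenyl bromide) | CC(C)=CCBr | starting material
3 | 2-(3-methylbut-2-en-1-yl)cyclohexane-1,3-dione | O=C1CCCC(=O)C1CC=C(C)C | intermediate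
4 | 3-methoxy-2-(3-methylbut-2-en-1-yl)cyclohex-2-en-1-one | COC1=C(CC=C(C)C)C(=O)CCC1 | intermediate
5 | lithium 5-methoxy-6-(3-methylbut-2-en-1-yl)cyclohexa-1,5-dien-1-olate (not isolated) | COC1=C(CC=C(C)C)C(O[Li])=CCC1 | intermediate
6 | 6-hydroxy-3-methoxy-2-(3-methylbut-2-en-1-yl)cyclohex-2-en-1-one (racemic) | COC1=C(CC=C(C)C)C(=O)C(O)CC1 | intermediate
7 | 3,6-dimethoxy-2-(3-methylbut-2-en-1-yl)cyclohex-2-en-1-one (racemic) | COC1=C(CC=C(C)C)C(=O)C(OC)CC1 | intermediate
8 | lithium 2,5-dimethoxy-6-(3-methylbut-2-en-1-yl)cyclohexa-1,5-dien-1-olate (not isolated) | COC1=C(O[Li])C(CC=C(C)C)=C(OC)CC1 | intermediate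
9 | 1,4-dimethoxy-3-(3-methylbut-2-en-1-yl)-2-(trimethylsilyloxy)cyclohexa-1,3-diene | COC1=C(O[Si](C)(C)C)C(CC=C(C)C)=C(OC)CC1 | intermediate
10 | 4-methoxyphenylacetyl chloride | COc1ccc(CC(Cl)=O)cc1 | starting material
11 | bis(trimethylsilyl)acetylene | C[Si](C)(C)C#C[Si](C)(C)C | starting material
12 | 1-(4-methoxyphenyl)-4-(trimethylsilyl)but-3-yn-2-one | COc1ccc(CC(=O)C#C[Si](C)(C)C)cc1 | intermediate
13 | 1-(4-methoxyphenyl)but-3-yn-2-one | COc1ccc(CC(=O)C#C)cc1 | intermediate
14 | 1-[1,4-dimethoxy-6-(3-methylbut-2-en-1-yl)-5-(trimethylsilyloxy)bicyclo[2.2.2]octa-2,5-dien-2-yl]-2-(4-methoxyphenyl)ethan-1-one (racemic, not isolated) | COC12CCC(OC)(C(C(=O)Cc3ccc(OC)cc3)=C1)C(CC=C(C)C)=C2O[Si](C)(C)C | intermediate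
15 | 1-[2,5-dimethoxy-3-(3-methylbut-2-en-1-yl)-4-(trimethylsilyloxy)phenyl]-2-(4-methoxyphenyl)ethan-1-one | COc1ccc(CC(=O)c2cc(OC)c(O[Si](C)(C)C)c(CC=C(C)C)c2OC)cc1 | intermediate
16 | 1-[4-hydroxy-2,5-dimethoxy-3-(3-methylbut-2-en-1-yl)phenyl]-2-(4-methoxyphenyl)ethan-1-one | COc1ccc(CC(=O)c2cc(OC)c(O)c(CC=C(C)C)c2OC)cc1 | intermediate
17 | 1-(5,8-dimethoxy-2,2-dimethyl-2H-chromen-6-yl)-2-(4-methoxyphenyl)ethan-1-one | COc1ccc(CC(=O)c2cc(OC)c3OC(C)(C)C=Cc3c2OC)cc1 | intermediate
18 | 1-(5,8-dimethoxy-2,2-dimethyl-2H-chromen-6-yl)-2-(4-methoxyphenyl)ethane-1,2-dione | COc1ccc(C(=O)C(=O)c2cc(OC)c3OC(C)(C)C=Cc3c2OC)cc1 | intermediate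
19 | 1-{5-[(dichloroboranyl)oxy]-8-methoxy-2,2-dimethyl-2H-chromen-6-yl}-2-(4-methoxyphenyl)ethane-1,2-dione (not isolated) | COc1ccc(C(=O)C(=O)c2cc(OC)c3OC(C)(C)C=Cc3c2OB(Cl)Cl)cc1 | intermediate
20 | dielsianone, 1-(5-hydroxy-8-methoxy-2,2-dimethyl-2H-chromen-6-yl)-2-(4-methoxyphenyl)ethane-1,2-dione | COc1ccc(C(=O)C(=O)c2cc(OC)c3c(c2O)C=CC(C)(C)O3)cc1 | target

## Step count and least certain steps

Total step count: 12. Longest linear sequence: 10 steps (steps 1 to 5 and 8 to 12, from 1); the ynone branch (steps 6 and 7) joins at step 8.

**Step 8, the key step.** Three processes may interfere.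
- Erosion of regiocontrol, since the two methoxy-bearing termini of 9 differ only through the internal silyloxy group against the internal alkyl group.
- Proton transfer from the acidic methylene of 13 to the silyl enol ether, which destroys the diene.
- Thermal oligomerisation of the terminal ynone before it is trapped.

Fallback, setting out from 9 and returning at 17: the ynone is replaced by methyl propiolate, a dienophile with no enolisable methylene and the longest record in this reaction type. Heating 9 with it in toluene should give methyl 1,4-dimethoxy-6-(3-methylbut-2-en-1-yl)-5-(trimethylsilyloxy)bicyclo[2.2.2]octa-2,5-diene-2-carboxylate F1, which loses ethylene to give methyl 2,5-dimethoxy-3-(3-methylbut-2-en-1-yl)-4-(trimethylsilyloxy)benzoate F2. Methanolysis with K2CO3 in MeOH gives methyl 4-hydroxy-2,5-dimethoxy-3-(3-methylbut-2-en-1-yl)benzoate F3. The palladium cyclisation of step 10 then gives methyl 5,8-dimethoxy-2,2-dimethyl-2H-chromene-6-carboxylate F4. MeNH(OMe)·HCl with isopropylmagnesium chloride converts this into N,5,8-trimethoxy-N,2,2-trimethyl-2H-chromene-6-carboxamide F5, to which 4-methoxybenzylmagnesium chloride adds once to give 17.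

**Step 5.** Deprotonation may stray to the vinylogous C4 position, and the very electron-rich trimethylsilyl enol ether may be lost by hydrolysis during isolation. Fallback, setting out from 7 and returning at 16: enolisation is switched from a lithium amide to electrophilic O-silylation followed by deprotonation (TBSOTf, Et3N, CH2Cl2, 0 °C). Under these equilibrating conditions the fully substituted, triply oxygenated diene should also be the more stable isomer, and the product 2-(tert-butyldimethylsilyloxy)-1,4-dimethoxy-3-(3-methylbut-2-en-1-yl)cyclohexa-1,3-diene F6 tolerates chromatography. Heating F6 with 13 as in step 8 should pass through 1-[5-(tert-butyldimethylsilyloxy)-1,4-dimethoxy-6-(3-methylbut-2-en-1-yl)bicyclo[2.2.2]octa-2,5-dien-2-yl]-2-(4-methoxyphenyl)ethan-1-one F7 to 1-[4-(tert-butyldimethylsilyloxy)-2,5-dimethoxy-3-(3-methylbut-2-en-1-yl)phenyl]-2-(4-methoxyphenyl)ethan-1-one F8. Tetrabutylammonium fluoride in THF then frees 16.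

**Step 6.** The activated acyl chloride may acylate the electron-rich ring of a second molecule, or lose carbon monoxide to a stabilised 4-methoxybenzyl cation, before it finds the alkynylsilane. Fallback, setting out from 10 and returning at 13, which bypasses 12 and step 7: 10 is converted with MeNH(OMe)·HCl and pyridine in CH2Cl2 into N-methoxy-2-(4-methoxyphenyl)-N-methylacetamide F9. Ethynylmagnesium bromide in THF at 0 °C, with a cold aqueous NaHSO4 quench to keep the liberated amine from adding to the ynone, then gives 13 directly.

**Step 10.** Oxypalladation may take the 5-exo course to an isopropenyl dihydrobenzofuran, or catalyst turnover may stall on the electron-rich phenol. Fallback, setting out from 16 and returning at 17: PhSeCl in CH2Cl2 at −78 °C should open the seleniranium ion at the tertiary carbon (6-endo) to give 1-[5,8-dimethoxy-2,2-dimethyl-3-(phenylselanyl)-3,4-dihydro-2H-chromen-6-yl]-2-(4-methoxyphenyl)ethan-1-one F10. H2O2 in THF at 0 °C oxidises it to 1-[5,8-dimethoxy-2,2-dimethyl-3-(phenylseleninyl)-3,4-dihydro-2H-chromen-6-yl]-2-(4-methoxyphenyl)ethan-1-one F11, whose syn-elimination can only involve the C4 hydrogens and gives 17.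

**Step 12.** The Lewis acid or the hydrogen chloride formed on quench may ionise the tertiary allylic C2–O1 bond and open ring C, or a second methyl ether (C8, flanked by O1) may be cleaved. Fallback, setting out from 17 and returning at 20: the order of the last two operations is reversed and the boron halide avoided. MgI2 in Et2O/toluene under warming removes the methyl group ortho to the ketone by magnesium chelation and iodide attack, giving 1-(5-hydroxy-8-methoxy-2,2-dimethyl-2H-chromen-6-yl)-2-(4-methoxyphenyl)ethan-1-one F12. The SeO2 oxidation of step 11 applied to F12 then gives 20.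

## Further compounds

F1 | step 8 | methyl 1,4-dimethoxy-6-(3-methylbut-2-en-1-yl)-5-(trimethylsilyloxy)bicyclo[2.2.2]octa-2,5-diene-2-carboxylate (racemic) | COC(=O)C1=CC2(OC)CCC1(OC)C(CC=C(C)C)=C2O[Si](C)(C)C
F2 | step 8 | methyl 2,5-dimethoxy-3-(3-methylbut-2-en-1-yl)-4-(trimethylsilyloxy)benzoate | COC(=O)c1cc(OC)c(O[Si](C)(C)C)c(CC=C(C)C)c1OC
F3 | step 8 | methyl 4-hydroxy-2,5-dimethoxy-3-(3-methylbut-2-en-1-yl)benzoate | COC(=O)c1cc(OC)c(O)c(CC=C(C)C)c1OC
F4 | step 8 | methyl 5,8-dimethoxy-2,2-dimethyl-2H-chromene-6-carboxylate | COC(=O)c1cc(OC)c2OC(C)(C)C=Cc2c1OC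
F5 | step 8 | N,5,8-trimethoxy-N,2,2-trimethyl-2H-chromene-6-carboxamide | CON(C)C(=O)c1cc(OC)c2OC(C)(C)C=Cc2c1OC
F6 | step 5 | 2-(tert-butyldimethylsilyloxy)-1,4-dimethoxy-3-(3-methylbut-2-en-1-yl)cyclohexa-1,3-diene | COC1=C(O[Si](C)(C)C(C)(C)C)C(CC=C(C)C)=C(OC)CC1
F7 | step 5 | 1-[5-(tert-butyldimethylsilyloxy)-1,4-dimethoxy-6-(3-methylbut-2-en-1-yl)bicyclo[2.2.2]octa-2,5-dien-2-yl]-2-(4-methoxyphenyl)ethan-1-one (racemic) | COC12CCC(OC)(C(C(=O)Cc3ccc(OC)cc3)=C1)C(CC=C(C)C)=C2O[Si](C)(C)C(C)(C)C
F8 | step 5 | 1-[4-(tert-butyldimethylsilyloxy)-2,5-dimethoxy-3-(3-methylbut-2-en-1-yl)phenyl]-2-(4-methoxyphenyl)ethan-1-one | COc1ccc(CC(=O)c2cc(OC)c(O[Si](C)(C)C(C)(C)C)c(CC=C(C)C)c2OC)cc1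
F9 | step 6 | N-methoxy-2-(4-methoxyphenyl)-N-methylacetamide | COc1ccc(CC(=O)N(C)OC)cc1
F10 | step 10 | 1-[5,8-dimethoxy-2,2-dimethyl-3-(phenylselanyl)-3,4-dihydro-2H-chromen-6-yl]-2-(4-methoxyphenyl)ethan-1-one (racemic) | COc1ccc(CC(=O)c2cc(OC)c3OC(C)(C)C([Se]c4ccccc4)Cc3c2OC)cc1
F11 | step 10 | 1-[5,8-dimethoxy-2,2-dimethyl-3-(phenylseleninyl)-3,4-dihydro-2H-chromen-6-yl]-2-(4-methoxyphenyl)ethan-1-one (mixture of stereoisomers) | COc1ccc(CC(=O)c2cc(OC)c3OC(C)(C)C([Se](=O)c4ccccc4)Cc3c2OC)cc1
F12 | step 12 | 1-(5-hydroxy-8-methoxy-2,2-dimethyl-2H-chromen-6-yl)-2-(4-methoxyphenyl)ethan-1-one | COc1ccc(CC(=O)c2cc(OC)c3OC(C)(C)C=Cc3c2O)cc1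
A1 | alternative 1 | 5,8-dimethoxy-2,2-dimethyl-2H-chromene | COc1ccc(OC)c2C=CC(C)(C)Oc12
A2 | alternative 1 | 2-hydroxy-3,6-dimethoxybenzaldehyde | COc1ccc(OC)c(C=O)c1O
A3 | alternative 1 | (2-methylprop-1-en-1-yl)boronic acid | CC(C)=CB(O)O
A4 | alternative 2 | 4-(tert-butyldimethylsilyloxy)-8-methoxy-6-[(4-methoxyphenyl)ethynyl]-2,2-dimethylchroman-5-ol (racemic) | COc1ccc(C#Cc2cc(OC)c3OC(C)(C)CC(O[Si](C)(C)C(C)(C)C)c3c2O)cc1
A5 | alternative 2 | pentacarbonyl{[4-(tert-butyldimethylsilyloxy)-6,6-dimethyl-5,6-dihydro-4H-pyran-2-yl](methoxy)methylidene}chromium (racemic) | COC(=[Cr])C1=CC(O[Si](C)(C)C(C)(C)C)CC(C)(C)O1.[C-]#[O+].[C-]#[O+].[C-]#[O+].[C-]#[O+].[C-]#[O+]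
A6 | alternative 2 | 1-(buta-1,3-diyn-1-yl)-4-methoxybenzene | COc1ccc(C#CC#C)cc1
A7 | alternative 3 | 2-[8-methoxy-5-(methoxymethoxy)-2,2-dimethyl-2H-chromen-6-yl]-1-(4-methoxyphenyl)-2-[(2,4,4-trimethylpentan-2-yl)imino]ethan-1-one | COc1ccc(C(=O)C(=NC(C)(C)CC(C)(C)C)c2cc(OC)c3OC(C)(C)C=Cc3c2OCOC)cc1
A8 | alternative 3 | 8-methoxy-5-(methoxymethoxy)-2,2-dimethyl-2H-chromene | COCOc1ccc(OC)c2OC(C)(C)C=Cc12
A9 | alternative 3 | 2-isocyano-2,4,4-trimethylpentane | [C-]#[N+]C(C)(C)CC(C)(C)C
A10 | alternative 3 | 4-methoxybenzoyl chloride | COc1ccc(C(Cl)=O)cc1
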